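No single first-order constant can describe the gamma run: the fall of Imd over the first 0.333 h gives 0.350 h⁻¹, while the readings from 2.00 h to 4.00 h give a slower 0.162 h⁻¹.

all flasks: Oth 0.172 M
- gamma: Imd 0.58 M; Rea 0.946 M; run made earlier
- teal: Imd 0.86 M; Rea 0.950 M; time 12 h
- blue: Imd 0.86 M; Rea 1.90 M; time 12 h

gamma run (percent of the Imd charged)

| time / h | Imd / % | Imd2 / % |
|---|---|---|
| 0.333 | 89 | 3 |
| 0.833 | 80 | 2 |
| 2.00 | 65 | 5 |
| 4.00 | 47 | 11 |

(scatter of a reading: 2 percentage points)

1. part of the Imd that has reacted at the end, teal
2. part of the Imd that has reacted at the end, blue
3. what raising the concentration of Rea from its lowest to its highest value here does to the part of the Imd that has reacted (changes below 5 percentage points count as none) (no change / it falls / it rises)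

- the numbers in the tables scatter by 2 percentage points (one standard deviation)
- what has gone from Imd into another species counts as reacted, even if it can come back
- no earlier run changes the charge of Rea; that part of a forecast is a guess

The way through is to follow the fraction of Imd left, stage by stage. For the first instants, this reckoning supposes that Oth takes Imd quickly, one for one. That cuts the fraction left to 70.3% in gamma and to 80.0% in teal and blue. In the middle, at 2.00 h, gamma holds 65% of its Imd, a little under that cut. Imd2 reads 5%, less than the part gone, so unseen forms hold the rest, and these count as reacted.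

Towards the end, the surviving Imd is taken to decay with Rea held at its charge (pseudo-first-order), which is a guess as to Rea, since no earlier run varies it. The last gamma reading then gives 0.107 M⁻¹ h⁻¹ as the clean decay constant: the logarithm of the fraction past the cut over the fraction left, divided by the Rea charge and the time. At 12 h the cut times the exponential of minus constant, Rea and time leaves 23.7% of the Imd in teal and 7.04% in blue. This reckoning therefore has 76.3% and 93.0% reacted, a rise of 17 percentage points.

The forecast gives 77% for teal, 89% for blue and it rises, lower than this reckoning on blue, saying “Rea order is untested”.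

The flask gives 70.1% reacted in teal and 90.9% in blue; with more Rea, it rises, by 21 points.

    Imd + Rea ⇌ Byp + Imd2 (K = 5.20, k = 1.30 × 10⁻⁵ M⁻¹ s⁻¹)
    Imd2 + Rea ⇌ Byp + Imd3 (K = 0.850, k = 4.70 × 10⁻⁶ M⁻¹ s⁻¹)
    Byp + Imd ⇌ Imd4, settled at all times (K = 280 M⁻¹)
    Oth + Imd → Ofp (k = 4.30 × 10⁻⁴ M⁻¹ s⁻¹)

Teal ends with 20.0% of its Imd as Ofp, the size of the cut, and with 29.9% of its Imd left against the reckoned 23.7%. Blue has 9.07% left against 7.04%. A neighbour of teal is charged with 0.24 M of Rea, all else held. The same constant leaves 58.8% of its Imd at 12.0 h, and that neighbour flask holds 63% of its Imd unbound.

(The numbers in the tables were computed for substances that don't exist, and the scatter is random.)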